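The route rests on cutting the bond between the central ketone carbon and the methine attached to C2 of the pentyl-bearing 4-pyranone ring. That methine is allylic to the ring C2=C3 bond and vinylogously conjugated to the ring C4 carbonyl, so a planar, stabilised radical forms there easily. A nickel–bis(oxazoline)-catalysed reductive acyl cross-coupling joins the chloride of this position, of any configuration, with the (S)-acid chloride of the ethyl-pyranone half; it makes the ketone and funnels both chloride enantiomers into the (R)-methine without base, sparing both epimerisable centres. The acid comes from symmetric 2,6-diethyl-3,5-dimethyl-4-pyranone by carboxylation and dynamic kinetic resolution; the chloride from 3-pentanone, a lactate and a hexanamide.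

Key step: step 10

Assumption: the 4-pyranon-2-yl ring is taken to behave like the aryl group of 2-arylpropanoic acids and 1-arylethyl chlorides, so the catalyst enantiomers in steps 3 and 10 are chosen by that analogy (the antipode is used if a model run shows the opposite sense). The lactate-derived centre of 9, 11 and 13–17 is erased at the radical stage of step 10, and its descriptors serve bookkeeping only.

Step 1
Reactants: 1 3-pentanone; 2 propanoic acid (two molecules are incorporated)
Product: 3 2,6-diethyl-3,5-dimethyl-4H-pyran-4-one
Conditions: polyphosphoric acid (medium), 2 (excess, at least 2 equiv), 130 °C; then ice/water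
Reagents that add atoms: propanoic acid (the second molecule of 2), CCC(=O)O
Why: Polyphosphoric acid-mediated ketone–carboxylic acid pyranone condensation, in which each of the two α-methylenes of 1 is C-acylated by one molecule of 2 and the resulting 1,3,5-triketone cyclodehydrates to the symmetric 4-pyranone (three molecules of water are lost overall), which has no stereocentre.

Step 2
Reactants: 3 2,6-diethyl-3,5-dimethyl-4H-pyran-4-one
Product: 5 rac-2-(6-ethyl-3,5-dimethyl-4-oxo-4H-pyran-2-yl)propanoic acid, via lithium dienolate 4 (not isolated)
Conditions: LiN(SiMe3)2 (1.05 equiv), THF, −78 °C; cannulated into CO2-saturated THF, −78 °C; cold 1 M HCl, extraction below 10 °C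
Reagents that add atoms: carbon dioxide, O=C=O
Why: γ-Deprotonation of a 2-alkyl-4-pyranone gives the vinylogous enolate 4, which is carboxylated at the exocyclic carbon (vinylogous enolate carboxylation); the twofold symmetry of 3 makes the two ethyl groups equivalent, inverse addition into excess CO2 should prevent a second carboxylation, and the new centre is deliberately formed racemic.

Step 3
Reactants: 5 rac-2-(6-ethyl-3,5-dimethyl-4-oxo-4H-pyran-2-yl)propanoic acid
Product: 7 di(naphthalen-1-yl)methyl (S)-2-(6-ethyl-3,5-dimethyl-4-oxo-4H-pyran-2-yl)propanoate, via mixed pivalic anhydride 6 (not isolated)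
Conditions: (S)-benzotetramisole (10 mol %), (t-BuCO)2O (2 equiv), i-Pr2NEt (4 equiv), di(naphthalen-1-yl)methanol (1.1 equiv), DMF, rt
Reagents that add atoms: di(naphthalen-1-yl)methanol, OC(c1cccc2ccccc12)c1cccc2ccccc12
Why: Isothiourea-catalysed acyl-transfer dynamic kinetic resolution of a 2-arylpropanoic-type acid, in which the mixed anhydride 6 racemises through its acidic methine (flanked by the anhydride carbonyl and pyranone C2) under i-Pr2NEt in DMF while the acyl-isothiouronium of one enantiomer is intercepted faster by the bulky diarylmethanol, so the chiral catalyst sets the (S) centre and the whole racemate should be funnelled into one ester.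

Step 4
Reactants: 7 di(naphthalen-1-yl)methyl (S)-2-(6-ethyl-3,5-dimethyl-4-oxo-4H-pyran-2-yl)propanoate
Product: 8 (S)-2-(6-ethyl-3,5-dimethyl-4-oxo-4H-pyran-2-yl)propanoic acid
Conditions: H2 (1 atm), Pd/C, EtOAc, rt; concentrated cold
Reagents that add atoms: none
Why: Hydrogenolysis of the benzhydryl-type ester C–O bond under neutral conditions should free the acid without touching the labile (S) methine or the fully substituted pyranone ring.

Step 5
Reactants: 1 3-pentanone; 9 ethyl (S)-2-((tert-butyldimethylsilyl)oxy)propanoate
Product: 11 (2S)-2-((tert-butyldimethylsilyl)oxy)-4-methylheptane-3,5-dione, via lithium enolate 10 (not isolated)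
Conditions: 1 (2.2 equiv), LiN(i-Pr)2 (2.2 equiv), THF, −78 °C; then 9, −78 → 0 °C; AcOH quench
Reagents that add atoms: none
Why: Crossed Claisen condensation of the lithium enolate of 1 with the activated α-silyloxy ester 9, driven by deprotonation of the 1,3-diketone by the second equivalent of enolate; the lactate centre is not enolised and the new methine between the carbonyls is a freely equilibrating mixture of no consequence.

Step 6
Reactants: 11 (2S)-2-((tert-butyldimethylsilyl)oxy)-4-methylheptane-3,5-dione; 12 N-methoxy-N-methylhexanamide
Product: 14 (2S)-2-((tert-butyldimethylsilyl)oxy)-4,6-dimethyldodecane-3,5,7-trione, via dilithium dianion 13 (not isolated)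
Conditions: LiN(i-Pr)2 (2.1 equiv), THF, −78 → 0 °C; then 12, −78 → −20 °C; AcOH quench
Reagents that add atoms: none
Why: Dianion acylation of a 1,3-diketone, in which the second deprotonation should occur at the unhindered ethyl CH2 and not at the silyloxy-bearing methine, and this more basic terminal carbon attacks the N-methoxy-N-methylamide, whose chelated tetrahedral adduct prevents over-addition; the two methyl-bearing centres are labile and irrelevant because both become sp2 in step 7.

Step 7
Reactants: 14 (2S)-2-((tert-butyldimethylsilyl)oxy)-4,6-dimethyldodecane-3,5,7-trione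
Product: 15 (S)-2-(1-((tert-butyldimethylsilyl)oxy)ethyl)-3,5-dimethyl-6-pentyl-4H-pyran-4-one
Conditions: PPh3 (3 equiv), CCl4, THF, rt
Reagents that add atoms: none
Why: Cyclodehydration of a 1,3,5-triketone to the 4-pyranone under Appel-type activation (one terminal enol becomes an enol phosphonium and is displaced by the other terminal enol oxygen in a six-membered ring closure), conditions that should leave the silyl ether in place and so block the competing 3(2H)-furanone closure of a free α-hydroxy ketone.

Step 8
Reactants: 15 (S)-2-(1-((tert-butyldimethylsilyl)oxy)ethyl)-3,5-dimethyl-6-pentyl-4H-pyran-4-one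
Product: 16 (S)-2-(1-hydroxyethyl)-3,5-dimethyl-6-pentyl-4H-pyran-4-one
Conditions: HF·pyridine, pyridine/THF, 0 °C → rt
Reagents that add atoms: none
Why: Fluoride-mediated silyl ether cleavage driven by the Si–F bond, under buffered conditions to which the pyranone is inert.

Step 9
Reactants: 16 (S)-2-(1-hydroxyethyl)-3,5-dimethyl-6-pentyl-4H-pyran-4-one
Product: 17 (R)-2-(1-chloroethyl)-3,5-dimethyl-6-pentyl-4H-pyran-4-one
Conditions: PPh3 (1.3 equiv), CCl4, CH2Cl2, 0 °C → rt
Reagents that add atoms: carbon tetrachloride, ClC(Cl)(Cl)Cl
Why: Appel reaction, in which the alkoxyphosphonium is displaced by chloride in an SN2 step accelerated by the adjacent pyranone π system, giving the chloride with nominal inversion, although its configuration is of no consequence for step 10.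

Step 10
Reactants: 8 (S)-2-(6-ethyl-3,5-dimethyl-4-oxo-4H-pyran-2-yl)propanoic acid; 17 (R)-2-(1-chloroethyl)-3,5-dimethyl-6-pentyl-4H-pyran-4-one
Product: 19 (2R,4S)-2-(3,5-dimethyl-4-oxo-6-pentyl-4H-pyran-2-yl)-4-(6-ethyl-3,5-dimethyl-4-oxo-4H-pyran-2-yl)pentan-3-one (the target), via (S)-acid chloride 18 (not isolated)
Conditions: 8 (1.3 equiv), 1-chloro-N,N,2-trimethylprop-1-en-1-amine (1.3 equiv), THF, 0 °C, 1 h; then added slowly to 17, NiCl2(dme) (10 mol %), (R,R)-Ph-BOX [2,2'-(propane-2,2-diyl)bis(4-phenyl-4,5-dihydrooxazole)] (22 mol %), Mn powder (3 equiv), 2,6-dimethylbenzoic acid (0.75 equiv), 3 Å MS, DMA/THF (3:7), 20 °C; neutral work-up, buffered silica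
Reagents that add atoms: none
Why: The acid chloride 18, made in the flask under neutral conditions, adds oxidatively to zerovalent nickel (formed by Mn reduction) to give a divalent acyl nickel chloride, while chlorine-atom abstraction from 17 by a low-valent nickel species releases the secondary radical at the methine on C2 of the pentyl pyranone ring, planar and delocalised over ring C2=C3 and the C4 carbonyl oxygen; radical capture gives an acyl(alkyl) trivalent nickel that reductively eliminates the new ketone–methine bond, and Mn turns the cycle over. The closest known reaction type is the nickel/bis(oxazoline)-catalysed enantioconvergent reductive acyl cross-coupling of acid chlorides with racemic secondary benzylic chlorides, with the 4-pyranon-2-yl ring here in the place of the arene. No ring is closed. The new (R) centre is set by the chiral bis(oxazoline)–nickel complex at the radical-capture and reductive-elimination stage, whatever the configuration of 17 (stereoconvergence), and the (S) centre should come unchanged from 8 because neither ketene nor enolate is expected to form in the absence of base. The step needs cross-coupling over homocoupling, secured by the different activation modes of the two chlorides (two-electron oxidative addition for the acyl chloride, halogen abstraction for the activated secondary chloride), and catalyst control over the resident (S) centre, which is the main uncertainty because the two methines sit 1,3 across the new ketone. The weakly acidic, reductive medium and a neutral work-up should keep both doubly activated methines of 19 from epimerising.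

Compound list
1 | 3-pentanone | CCC(=O)CC | starting material
2 | propanoic acid (two molecules are built into 3) | CCC(=O)O | starting material
3 | 2,6-diethyl-3,5-dimethyl-4H-pyran-4-one | CCc1oc(CC)c(C)c(=O)c1C | intermediate
4 | lithium 6-ethyl-2-ethylidene-3,5-dimethyl-2H-pyran-4-olate (dienolate of 3, not isolated) | CC=C1OC(CC)=C(C)C([O-])=C1C.[Li+] | intermediate
5 | rac-2-(6-ethyl-3,5-dimethyl-4-oxo-4H-pyran-2-yl)propanoic acid | OC(=O)C(C)c1oc(CC)c(C)c(=O)c1C | intermediate
6 | 2-(6-ethyl-3,5-dimethyl-4-oxo-4H-pyran-2-yl)propanoic pivalic anhydride (racemising, not isolated) | CC(C)(C)C(=O)OC(=O)C(C)c1oc(CC)c(C)c(=O)c1C | intermediate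
7 | di(naphthalen-1-yl)methyl (S)-2-(6-ethyl-3,5-dimethyl-4-oxo-4H-pyran-2-yl)propanoate | O=C(OC(c1cccc2ccccc12)c1cccc2ccccc12)[C@@H](C)c1oc(CC)c(C)c(=O)c1C | intermediate
8 | (S)-2-(6-ethyl-3,5-dimethyl-4-oxo-4H-pyran-2-yl)propanoic acid | OC(=O)[C@@H](C)c1oc(CC)c(C)c(=O)c1C | intermediate
9 | ethyl (S)-2-((tert-butyldimethylsilyl)oxy)propanoate | CCOC(=O)[C@H](C)O[Si](C)(C)C(C)(C)C | starting material
10 | lithium pent-2-en-3-olate (enolate of 1, not isolated) | CC=C([O-])CC.[Li+] | intermediate
11 | (2S)-2-((tert-butyldimethylsilyl)oxy)-4-methylheptane-3,5-dione (C4 epimers and enol forms) | C[C@H](O[Si](C)(C)C(C)(C)C)C(=O)C(C)C(=O)CC | intermediate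
12 | N-methoxy-N-methylhexanamide | CCCCCC(=O)N(C)OC | starting material
13 | dilithium (2S)-2-((tert-butyldimethylsilyl)oxy)-4-methylhepta-3,5-diene-3,5-bis(olate) (dianion of 11, not isolated) | C[C@H](O[Si](C)(C)C(C)(C)C)C([O-])=C(C)C([O-])=CC.[Li+].[Li+] | intermediate
14 | (2S)-2-((tert-butyldimethylsilyl)oxy)-4,6-dimethyldodecane-3,5,7-trione (C4/C6 epimers and enol forms) | C[C@H](O[Si](C)(C)C(C)(C)C)C(=O)C(C)C(=O)C(C)C(=O)CCCCC | intermediate
15 | (S)-2-(1-((tert-butyldimethylsilyl)oxy)ethyl)-3,5-dimethyl-6-pentyl-4H-pyran-4-one | CCCCCc1oc([C@H](C)O[Si](C)(C)C(C)(C)C)c(C)c(=O)c1C | intermediate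
16 | (S)-2-(1-hydroxyethyl)-3,5-dimethyl-6-pentyl-4H-pyran-4-one | CCCCCc1oc([C@H](C)O)c(C)c(=O)c1C | intermediate
17 | (R)-2-(1-chloroethyl)-3,5-dimethyl-6-pentyl-4H-pyran-4-one (enantiomeric purity immaterial) | CCCCCc1oc([C@@H](C)Cl)c(C)c(=O)c1C | intermediate
18 | (S)-2-(6-ethyl-3,5-dimethyl-4-oxo-4H-pyran-2-yl)propanoyl chloride (not isolated) | ClC(=O)[C@@H](C)c1oc(CC)c(C)c(=O)c1C | intermediate
19 | (2R,4S)-2-(3,5-dimethyl-4-oxo-6-pentyl-4H-pyran-2-yl)-4-(6-ethyl-3,5-dimethyl-4-oxo-4H-pyran-2-yl)pentan-3-one; R at the methine on the pentyl pyranone, S at the methine on the ethyl pyranone | CCCCCc1oc([C@@H](C)C(=O)[C@@H](C)c2oc(CC)c(C)c(=O)c2C)c(C)c(=O)c1C | target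

Total step count: 10. Longest linear sequence: 6 steps (steps 5, 6, 7, 8, 9, 10); the acid branch (steps 1–4) joins at step 10.

Steps most likely to fail

Step 10. The coupling may suffer from dimerisation of the pyranonyl-ethyl radical, from slow reaction of two hindered, branched partners, from erosion of the (S) centre through reversible ketene formation from 18 in DMA, or from a mismatch between ligand control and the resident centre. The fallback makes the same bond in a two-electron manifold, a palladium-catalysed enantioconvergent Fukuyama coupling, and sets out from 8 and 17. Acid 8 is converted with ethanethiol, EDC·HCl and HOBt in CH2Cl2 at 0 °C into S-ethyl (S)-2-(6-ethyl-3,5-dimethyl-4-oxo-4H-pyran-2-yl)propanethioate F1, a configurationally sturdier acyl donor. Chloride 17 is treated with Zn dust and LiCl in THF to give the racemic, configurationally labile chloro[1-(3,5-dimethyl-4-oxo-6-pentyl-4H-pyran-2-yl)ethyl]zinc F2. F1 and F2 are then coupled with Pd(OAc)2 and a chiral monodentate phosphoramidite ligand in THF at rt, so that the rapidly inverting zinc reagent should be funnelled into the (R) centre, and the sequence returns to the route at 19.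

Step 3. Enantiodiscrimination may be weak because the pyranone is not a true arene, and the product ester may slowly epimerise under the amine base. The fallback replaces the acyl-transfer catalyst by a hydrolase and sets out from 5. Acid 5 is esterified with trimethylsilyldiazomethane in toluene/MeOH to methyl rac-2-(6-ethyl-3,5-dimethyl-4-oxo-4H-pyran-2-yl)propanoate F3. F3 is subjected to kinetic resolution with Candida rugosa lipase (a triacylglycerol lipase, (S)-selective on 2-arylpropanoates) in pH 7 phosphate buffer/toluene at rt. The (S)-ester should be hydrolysed to the acid, the unreacted (R)-ester is racemised with DBU and recycled, and the sequence returns to the route at 8, bypassing 6, 7 and step 4.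

Step 6. Proton transfer from the enolisable amide to the dianion, deprotonation at the silyloxy methine and reaction at oxygen may all lower conversion. The fallback moves the bond formation to the aldehyde oxidation level and sets out from 11. The dianion 13 (LiN(i-Pr)2, THF, −78 → 0 °C) is added to hexanal at −78 °C and quenched with AcOH to give (2S)-2-((tert-butyldimethylsilyl)oxy)-7-hydroxy-4,6-dimethyldodecane-3,5-dione F4. Oxidation of F4 with Dess–Martin periodinane in CH2Cl2 at rt returns to the route at 14.

Further compounds
F1 | step 10 | S-ethyl (S)-2-(6-ethyl-3,5-dimethyl-4-oxo-4H-pyran-2-yl)propanethioate | CCSC(=O)[C@@H](C)c1oc(CC)c(C)c(=O)c1C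
F2 | step 10 | chloro[1-(3,5-dimethyl-4-oxo-6-pentyl-4H-pyran-2-yl)ethyl]zinc (racemic) | CCCCCc1oc(C(C)[Zn]Cl)c(C)c(=O)c1C
F3 | step 3 | methyl rac-2-(6-ethyl-3,5-dimethyl-4-oxo-4H-pyran-2-yl)propanoate | COC(=O)C(C)c1oc(CC)c(C)c(=O)c1C
F4 | step 6 | (2S)-2-((tert-butyldimethylsilyl)oxy)-7-hydroxy-4,6-dimethyldodecane-3,5-dione (mixture of diastereomers) | C[C@H](O[Si](C)(C)C(C)(C)C)C(=O)C(C)C(=O)C(C)C(O)CCCCC
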